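Take the substrate that the east run has not turned into product by 25.0 min: 86.0% of the charge. Work out what gets at that leftover, one process at a time.

| flask | substrate | coupling partner | remark | time |
|---|---|---|---|---|
| east | 0.31 M | 1.05 equiv | run made earlier |  |
| north-east | 0.31 M | 0.53 equiv | run made earlier |  |
| north | 0.31 M | 2.1 equiv | run made earlier |  |
| south-west | 0.46 M | 1.05 equiv | run made earlier |  |
| teal | 0.31 M | 1.05 equiv | a closed flask charged with all of it at once and left for 40 min | 40 min |
| blue | 0.31 M | 1.05 equiv | a single well-mixed tank run continuously and read at steady state, 40 min in it on average |  |
| red | 0.31 M | 1.05 equiv (fed, over 20.0 min) | all but coupling partner at the start; coupling partner goes in evenly over 20.0 min, the run ends at 40 min | 40 min |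
| grey | 0.31 M (fed, over 20.0 min) | 1.05 equiv | all but substrate at the start; substrate goes in evenly over 20.0 min, the run ends at 40 min | 40 min |

| east: time / min | east: product / % | north-east: time / min | north-east: product / % | north: time / min | north: product / % | south-west: time / min | south-west: product / % |
|---|---|---|---|---|---|---|---|
| 2.00 | 2 | 5.00 | 3 | 5.00 | 10 | 2.00 | 6 |
| 4.00 | 1 | 10.0 | 3 | 10.0 | 22 | 6.00 | 5 |
| 6.00 | 3 | 15.0 | 5 | 15.0 | 29 | 12.0 | 14 |
| 12.0 | 7 | 20.0 | 4 | 20.0 | 34 | 15.0 | 18 |
| 25.0 | 14 | 25.0 | 6 | 25.0 | 41 | 25.0 | 27 |

(standard deviation of a reading: 2 percentage points)

- in percentages every species weighs as the substrate in it: one homo dimer counts as two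
- the stated concentrations are those of everything mixed, before any reaction; amounts are the same in each set-up
- what may be going on: substrate + coupling partner -> product + by-product; 2 substrate -> homo dimer; substrate + coupling partner + by-product -> product + 2 by-product
- the feed brings no volume worth counting
- the earlier runs were made in a closed, stirred flask

* the set-up with the highest amount of product at the outlet or at the end, in percent of the substrate put in ("none" if the first two lie within 2 percentage points) (teal / blue / red / grey / none)
* amount of product at the outlet or at the end, in percent of the substrate put in, teal
* amount of product at the outlet or at the end, in percent of the substrate put in, blue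
* amount of product at the outlet or at the end, in percent of the substrate put in, red
* amount of product at the outlet or at the end, in percent of the substrate put in, grey

First put in the main step by itself. Divide the product at 25.0 min by the time and by the partner charged, and call this pace K; this step gives the same K in every run. It doesn't: the north-east run gives 2.43 × 10⁻⁴ M⁻¹ s⁻¹ and the north run 4.20 × 10⁻⁴ M⁻¹ s⁻¹, which is larger, though the readings scatter by 2 percentage points.

Next add the by-product step (autocatalysis). Each product brings one by-product, and over a run the mean by-product is about half the end value: 9.30 mM in the north-east run, 0.0636 M in the north run. Draw a straight line through these two points. At zero by-product it gives a base pace 2.13 × 10⁻⁴ M⁻¹ s⁻¹, and it doubles that pace at c*, the by-product concentration where the by-product step matches the main step, read here as 0.0656 M.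

Now solve both ends and join them. With no by-product, 40 min gives 16.7% in either vessel. The feedback gain G, the by-product bred per by-product held, is 0.787 for blue, which holds its end level throughout, but 0.394 for teal, which averages half of it. So teal comes to 27.5% and blue to 78.4%, higher.

Last add the rest: falling partner and substrate, and the homo dimer path. These pull both numbers down, blue's furthest, but I still put blue first and red, with its late partner, last.

The forecast differs: “Because the order is high, keeping concentrations high wins, so batch is best.” It names teal, with teal 20.5%, blue 16%, red 14% and grey 15.5%.

The flask gives blue as best, with teal 21.6%, blue 37.1%, red 10.6% and grey 21.9%.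

    substrate + coupling partner → product + by-product (k = 3.60 × 10⁻⁴ M⁻¹ s⁻¹)
    2 substrate → homo dimer (k = 0.00240 M⁻¹ s⁻¹)
    substrate + coupling partner + by-product → product + 2 by-product (k = 0.0180 M⁻² s⁻¹)

Hold red against blue. Substrate in the red flask stands as high as 0.310 M, while the blue tank keeps it at 0.0937 M and holds 0.115 M of by-product, above the c* of 0.0656 M read from the runs. Take the path to homo dimer away and blue no longer comes first, and red's deficit to blue shrinks from 27 points to 8.3 points; that path is one part of the gap, and 8.3 points remains.

The readings are calculated for an exercise, noise included.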